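The route rests on cutting the bond between C5 (side-chain carbinol) and C6 (the tetrahydrofuran CH bonded to the ring oxygen; prostanoid numbering). C6 sits in a cis-fused 2-oxabicyclo[3.3.0]octenone, flanked by the ring oxygen and the exo C7 oxygen, so its oxocarbenium ion should accept a carbon nucleophile on the convex face, cis to O7. In the key step a bicyclic methyl acetal (C6 acetal, free C7–OH, chloro enone in place) is alkynylated with the stannylated C1–C5 alkynoate; the alkyne is a masked C5 ketone, unveiled through an O7 silicon tether and reduced 1,3-syn. One bought stereocentre, (S)-4-silyloxycyclopentenone, sets C12; an anti-aldol relays C12 to C8 and C7.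

Key step: step 10

Remark (numbering): C1 is the ester carbon, C5 and C7 carry the acetoxy groups, C6 is the ring CH next to the ring oxygen, C8 and C12 are the ring-fusion carbons, C9 is the ketone, C10 carries chlorine.
Remark (chemistry): 2,2-dimethoxyacetaldehyde is sold as an aqueous solution and is extracted, dried and distilled before step 7; 14 is used as the mixture of C6 epimers.

Step 1
Reactants: 1 (Z)-oct-2-en-1-ol
Product: 2 (Z)-1-chlorooct-2-ene
Conditions: NCS, Me2S, CH2Cl2, −20 → 0 °C
Reagents that add atoms: N-chlorosuccinimide, O=C1CCC(=O)N1Cl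
Why: Corey–Kim chlorination: chloride displaces the alkoxysulfonium ion at the primary carbon (SN2), so neither allylic transposition nor Z→E isomerisation should occur.

Step 2
Reactants: 2 (Z)-1-chlorooct-2-ene; 3 (S)-4-(tert-butyldimethylsilyloxy)cyclopent-2-en-1-one
Product: 5 (1R,4S)-4-(tert-butyldimethylsilyloxy)-1-[(Z)-oct-2-enyl]cyclopent-2-en-1-ol, via (Z)-oct-2-enylbarium chloride 4 (not isolated)
Conditions: BaI2, lithium biphenylide, THF, rt (activated Ba); 2, −78 °C; then 3, −78 °C; aq. NH4Cl
Reagents that add atoms: none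
Why: Allylbarium 1,2-addition: allylic barium reagents add to ketones and enones through their α-carbon with retention of the Z geometry, and attack anti to the C4 silyloxy group should make the new carbinol carbon R (the minor syn adduct, which would end as the enantiomer after step 4, is removed by chromatography).

Step 3
Reactants: 5 (1R,4S)-4-(tert-butyldimethylsilyloxy)-1-[(Z)-oct-2-enyl]cyclopent-2-en-1-ol
Product: 6 (1R,4S)-1-[(Z)-oct-2-enyl]cyclopent-2-ene-1,4-diol
Conditions: TBAF, THF, 0 °C → rt; aq. NH4Cl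
Reagents that add atoms: none
Why: Fluoride-induced desilylation (strong Si–F bond) frees the secondary alcohol without touching either stereocentre.

Step 4
Reactants: 6 (1R,4S)-1-[(Z)-oct-2-enyl]cyclopent-2-ene-1,4-diol
Product: 7 (R)-4-hydroxy-4-[(Z)-oct-2-enyl]cyclopent-2-en-1-one
Conditions: activated MnO2, CH2Cl2, rt
Reagents that add atoms: none
Why: Allylic oxidation with MnO2 affects only the secondary allylic alcohol because the tertiary one has no carbinol hydrogen, and it erases the bought stereocentre once it has set the quaternary carbon.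

Step 5
Reactants: 7 (R)-4-hydroxy-4-[(Z)-oct-2-enyl]cyclopent-2-en-1-one
Product: 8 (4R)-2,3-epoxy-4-hydroxy-4-[(Z)-oct-2-enyl]cyclopentan-1-one (epoxide syn to the hydroxyl)
Conditions: 30% H2O2, NaOH (cat.), MeOH, 0 °C
Reagents that add atoms: hydrogen peroxide, OO
Why: Weitz–Scheffer nucleophilic epoxidation attacks only the electron-poor enone and leaves the isolated Z-alkene; the epoxide configuration (drawn syn to the hydroxyl) is immaterial because both epoxide carbons become sp2 in step 6.

Step 6
Reactants: 8 (4R)-2,3-epoxy-4-hydroxy-4-[(Z)-oct-2-enyl]cyclopentan-1-one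
Product: 10 (R)-2-chloro-4-hydroxy-4-[(Z)-oct-2-enyl]cyclopent-2-en-1-one, via chlorohydrin 9 (not isolated)
Conditions: conc. HCl, THF, 0 °C → rt
Reagents that add atoms: hydrogen chloride, Cl
Why: Acid-mediated epoxide opening by chloride at the α-carbon (SN2, away from the quaternary carbon) followed by acid-catalysed β-elimination of water is the classical conversion of an α,β-epoxy ketone into an α-chloro enone.

Step 7
Reactants: 10 (R)-2-chloro-4-hydroxy-4-[(Z)-oct-2-enyl]cyclopent-2-en-1-one; 11 2,2-dimethoxyacetaldehyde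
Product: 13 (4R,5S)-2-chloro-4-hydroxy-5-[(1S)-1-hydroxy-2,2-dimethoxyethyl]-4-[(Z)-oct-2-enyl]cyclopent-2-en-1-one, via dilithium alkoxide enolate 12 (not isolated)
Conditions: LDA (2.2 equiv), THF, −78 °C (10 added to the base); 11, −78 °C; AcOH, −78 °C
Reagents that add atoms: none
Why: Lithium aldol addition of the alkoxide–enolate dianion: the ring-locked (E)-enolate should react through a Zimmerman–Traxler chair (anti aldol) on the face of the lithium alkoxide, anti to the octenyl chain, which sets C8 (S) and C7 (S) in one event, while the alkoxide form prevents E1cB loss of the tertiary oxygen.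

Step 8
Reactants: 13 (4R,5S)-2-chloro-4-hydroxy-5-[(1S)-1-hydroxy-2,2-dimethoxyethyl]-4-[(Z)-oct-2-enyl]cyclopent-2-en-1-one
Product: 14 (3S,3aS,6aR)-5-chloro-3-hydroxy-2-methoxy-6a-[(Z)-oct-2-enyl]-2,3,3a,6a-tetrahydro-4H-cyclopenta[b]furan-4-one (both C2 epimers)
Conditions: PPTS (cat.), 5 Å MS, CH2Cl2, 0 °C → rt
Reagents that add atoms: none
Why: Acid-catalysed transacetalisation: the tertiary hydroxyl closes the tetrahydrofuran by 5-exo attack on the oxocarbenium ion, which is possible only for the C8 epimer cis to that oxygen and gives the cis-fused bicycle with the C7 hydroxyl exo; the C6 epimers are used together since C6 becomes planar in step 10.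

Step 9
Reactants: 15 methyl pent-4-ynoate
Product: 16 methyl 5-(tributylstannyl)pent-4-ynoate
Conditions: Bu3SnOMe, neat, 60 °C, reduced pressure (removal of MeOH)
Reagents that add atoms: tributyltin methoxide, CCCC[Sn](CCCC)(CCCC)OC
Why: Stannylation of the terminal alkyne by a tin alkoxide is an acid–base exchange driven by removal of methanol and tolerates the ester that a lithium acetylide would attack.

Step 10
Reactants: 14 bicyclic methyl acetal (C6 epimers); 16 methyl 5-(tributylstannyl)pent-4-ynoate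
Product: 17 methyl 5-[(2S,3S,3aS,6aR)-5-chloro-3-hydroxy-6a-[(Z)-oct-2-enyl]-4-oxo-3,3a,4,6a-tetrahydro-2H-cyclopenta[b]furan-2-yl]pent-4-ynoate
Conditions: 16 (2.5 equiv), BF3·OEt2 (2.5 equiv), 4 Å MS, CH2Cl2, −78 → −20 °C; aq. KF/NaHCO3
Reagents that add atoms: none
Why: BF3 ionises the anomeric methoxy group of 14 to the bicyclic oxocarbenium ion at C6, which is attacked by the tin-bearing sp carbon of 16 (ipso substitution through a β-stannyl vinyl cation, then loss of the tin group), so that C5 and C6 are joined and the whole C1–C5 chain arrives as an alkyne that is a masked C5 ketone. The closest known reaction type is the Lewis-acid C-glycosylation of furanosyl acetals with alkynylstannanes and alkynylsilanes. No ring is closed in this step. The new stereocentre C6 is controlled by the substrate: attack on the convex (exo) face of the cis-fused bicycle coincides with inside attack on the envelope that has the C7 oxygen pseudo-equatorial (the 1,2-cis preference of 2-oxy five-membered oxocarbenium ions), so C5 should enter cis to O7 and to H8. The step needs facial selectivity at C6 and chemoselectivity for the oxocarbenium ion over the ketone, the chloro enone and the Z-alkene; the first is secured by the ring fusion and the non-participating free C7 hydroxyl, the second by the low temperature and by a π-nucleophile that does not add to hindered ketones (an excess of 16 covers loss by protonation).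

Step 11
Reactants: 17 alkynyl C-glycoside
Product: 19 tricyclic (E)-alkylidene 1,2-oxasilolane (SiMe2 bonded to O7 and to C5; C5=C4 exocyclic), via dimethylsilyl ether 18 (not isolated)
Conditions: (HMe2Si)2NH, neat, 40 °C; evaporate; Pt2(dvds)3 (1 mol %), THF, rt
Reagents that add atoms: 1,1,3,3-tetramethyldisilazane, C[SiH](C)N[SiH](C)C
Why: Silylation of O7 followed by platinum-catalysed intramolecular syn-hydrosilylation (Tamao–Ito type) closes the oxasilolane in the 5-exo-dig mode, so silicon ends on C5 and not on C4, and the alkene geometry is irrelevant.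

Step 12
Reactants: 19 tricyclic alkylidene oxasilolane
Product: 20 methyl 5-[(2R,3S,3aS,6aR)-5-chloro-3-hydroxy-6a-[(Z)-oct-2-enyl]-4-oxo-3,3a,4,6a-tetrahydro-2H-cyclopenta[b]furan-2-yl]-5-oxopentanoate
Conditions: 30% H2O2, KHF2, DMF, rt
Reagents that add atoms: hydrogen peroxide, OO
Why: Tamao–Fleming oxidation of the alkenyl–silicon bond gives the enol and hence the C5 ketone and frees O7–H, under weakly acidic fluoride/peroxide conditions that should neither epoxidise the chloro enone nor epimerise C6.

Step 13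
Reactants: 20 β-hydroxy ketone
Product: 22 methyl (5R)-5-[(2S,3S,3aS,6aR)-5-chloro-3-hydroxy-6a-[(Z)-oct-2-enyl]-4-oxo-3,3a,4,6a-tetrahydro-2H-cyclopenta[b]furan-2-yl]-5-hydroxypentanoate, via diethylboron chelate 21 (not isolated)
Conditions: Et2BOMe (1.1 equiv), THF–MeOH (4:1), −78 °C; NaBH4 (1.1 equiv), −78 °C; AcOH; MeOH co-evaporation
Reagents that add atoms: none
Why: Narasaka–Prasad reduction: external hydride attacks the six-membered diethylboron chelate of O7 and the C5 carbonyl to give the 1,3-syn diol (C5 R), and the C9 ketone is not activated because O7 and C9 are trans on the ring and cannot chelate.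

Step 14
Reactants: 22 diol
Product: 23 methyl (5R)-5-acetoxy-5-[(2S,3S,3aS,6aR)-3-acetoxy-5-chloro-6a-[(Z)-oct-2-enyl]-4-oxo-3,3a,4,6a-tetrahydro-2H-cyclopenta[b]furan-2-yl]pentanoate (CNP0318775.1)
Conditions: Ac2O, pyridine, DMAP (cat.), CH2Cl2, 0 °C
Reagents that add atoms: acetic anhydride, CC(=O)OC(C)=O
Why: DMAP-catalysed acylation of both secondary alcohols at low temperature; E1cB loss of the β-acetoxy group is disfavoured because it would place a double bond at the ring-fusion carbon.

Compound list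
1 | (Z)-oct-2-en-1-ol | CCCCC/C=C\CO | starting material
2 | (Z)-1-chlorooct-2-ene | CCCCC/C=C\CCl | intermediate
3 | (S)-4-(tert-butyldimethylsilyloxy)cyclopent-2-en-1-one | O=C1C=C[C@@H](O[Si](C)(C)C(C)(C)C)C1 | starting material
4 | (Z)-oct-2-enylbarium chloride (not isolated) | CCCCC/C=C\C[Ba]Cl | intermediate
5 | (1R,4S)-4-(tert-butyldimethylsilyloxy)-1-[(Z)-oct-2-enyl]cyclopent-2-en-1-ol | CCCCC/C=C\C[C@]1(O)C=C[C@@H](O[Si](C)(C)C(C)(C)C)C1 | intermediate
6 | (1R,4S)-1-[(Z)-oct-2-enyl]cyclopent-2-ene-1,4-diol | CCCCC/C=C\C[C@]1(O)C=C[C@@H](O)C1 | intermediate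
7 | (R)-4-hydroxy-4-[(Z)-oct-2-enyl]cyclopent-2-en-1-one | CCCCC/C=C\C[C@]1(O)C=CC(=O)C1 | intermediate
8 | (4R)-2,3-epoxy-4-hydroxy-4-[(Z)-oct-2-enyl]cyclopentan-1-one, epoxide syn to OH | CCCCC/C=C\C[C@]1(O)[C@H]2O[C@H]2C(=O)C1 | intermediate
9 | (4R)-2-chloro-3,4-dihydroxy-4-[(Z)-oct-2-enyl]cyclopentan-1-one, Cl trans to 3-OH (not isolated) | CCCCC/C=C\C[C@]1(O)[C@@H](O)[C@H](Cl)C(=O)C1 | intermediate
10 | (R)-2-chloro-4-hydroxy-4-[(Z)-oct-2-enyl]cyclopent-2-en-1-one | CCCCC/C=C\C[C@]1(O)C=C(Cl)C(=O)C1 | intermediate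
11 | 2,2-dimethoxyacetaldehyde | COC(OC)C=O | starting material
12 | dilithium alkoxide enolate of 10 (not isolated) | CCCCC/C=C\C[C@]1(O[Li])C=C(Cl)C(O[Li])=C1 | intermediate
13 | (4R,5S)-2-chloro-4-hydroxy-5-[(1S)-1-hydroxy-2,2-dimethoxyethyl]-4-[(Z)-oct-2-enyl]cyclopent-2-en-1-one | CCCCC/C=C\C[C@]1(O)C=C(Cl)C(=O)[C@H]1[C@H](O)C(OC)OC | intermediate
14 | (3S,3aS,6aR)-5-chloro-3-hydroxy-2-methoxy-6a-[(Z)-oct-2-enyl]-2,3,3a,6a-tetrahydro-4H-cyclopenta[b]furan-4-one, both C2 epimers | CCCCC/C=C\C[C@]12C=C(Cl)C(=O)[C@H]1[C@H](O)C(OC)O2 | intermediate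
15 | methyl pent-4-ynoate | C#CCCC(=O)OC | starting material
16 | methyl 5-(tributylstannyl)pent-4-ynoate | CCCC[Sn](CCCC)(CCCC)C#CCCC(=O)OC | intermediate
17 | methyl 5-[(2S,3S,3aS,6aR)-5-chloro-3-hydroxy-6a-[(Z)-oct-2-enyl]-4-oxo-3,3a,4,6a-tetrahydro-2H-cyclopenta[b]furan-2-yl]pent-4-ynoate | CCCCC/C=C\C[C@]12C=C(Cl)C(=O)[C@H]1[C@H](O)[C@H](C#CCCC(=O)OC)O2 | intermediate
18 | 3-O-dimethylsilyl ether of 17 (not isolated) | CCCCC/C=C\C[C@]12C=C(Cl)C(=O)[C@H]1[C@H](O[SiH](C)C)[C@H](C#CCCC(=O)OC)O2 | intermediate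
19 | tricyclic (E)-alkylidene 1,2-oxasilolane (SiMe2 between O7 and C5, C5=C4 exocyclic) | CCCCC/C=C\C[C@]12C=C(Cl)C(=O)[C@H]1[C@@H]3O[Si](C)(C)/C(=C/CCC(=O)OC)[C@@H]3O2 | intermediate
20 | methyl 5-[(2R,3S,3aS,6aR)-5-chloro-3-hydroxy-6a-[(Z)-oct-2-enyl]-4-oxo-3,3a,4,6a-tetrahydro-2H-cyclopenta[b]furan-2-yl]-5-oxopentanoate | CCCCC/C=C\C[C@]12C=C(Cl)C(=O)[C@H]1[C@H](O)[C@H](C(=O)CCCC(=O)OC)O2 | intermediate
21 | O7-diethylboryl chelate of 20 (not isolated) | CCCCC/C=C\C[C@]12C=C(Cl)C(=O)[C@H]1[C@H](OB(CC)CC)[C@H](C(=O)CCCC(=O)OC)O2 | intermediate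
22 | methyl (5R)-5-[(2S,3S,3aS,6aR)-5-chloro-3-hydroxy-6a-[(Z)-oct-2-enyl]-4-oxo-3,3a,4,6a-tetrahydro-2H-cyclopenta[b]furan-2-yl]-5-hydroxypentanoate | CCCCC/C=C\C[C@]12C=C(Cl)C(=O)[C@H]1[C@H](O)[C@H]([C@@H](CCCC(=O)OC)O)O2 | intermediate
23 | methyl (5R)-5-acetoxy-5-[(2S,3S,3aS,6aR)-3-acetoxy-5-chloro-6a-[(Z)-oct-2-enyl]-4-oxo-3,3a,4,6a-tetrahydro-2H-cyclopenta[b]furan-2-yl]pentanoate | CCCCC/C=C\C[C@]12C=C(Cl)C(=O)[C@H]1[C@H](OC(C)=O)[C@H]([C@@H](CCCC(=O)OC)OC(C)=O)O2 | target

Total step count: 14. Longest linear sequence: 13 steps (steps 1–8 and 10–14, from (Z)-oct-2-en-1-ol); step 9 is a one-step side branch.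

Steps most likely to fail

Step 10 (key step). Facial selectivity at C6 may be eroded, because the octenyl methylene on C12 also lies on the convex face, and part of the stannane may be protonated by the free hydroxyl before it reacts. The fallback delivers the carbon intramolecularly from O7 through a temporary silicon connection. Setting out from 14, exchange of the anomeric methoxy group with benzeneselenol and BF3·OEt2 would give the phenylselenoacetal (3S,3aS,6aR)-5-chloro-3-hydroxy-6a-[(Z)-oct-2-enyl]-2-(phenylselanyl)-2,3,3a,6a-tetrahydro-4H-cyclopenta[b]furan-4-one F1. Its C7 hydroxyl would be silylated (imidazole, CH2Cl2) with methyl 5-[chloro(dimethyl)silyl]pent-4-ynoate F2, made from 15 with excess dichlorodimethylsilane, Zn(OTf)2 and Et3N, to give the tethered alkynylsilyl ether F3. Bu3SnH with Et3B/air at 0 °C would then generate the C6 radical (the low temperature is meant to suppress fragmentation of the ring C–O bond). Its 5-exo-dig closure onto the silicon-bearing alkyne carbon can only take place cis to O7 and leads to 19 (as an E/Z mixture, both oxidised to 20 in step 12), where the route is rejoined.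

Step 7. The lithium aldol may show low anti/syn selectivity or react in part on the face of the octenyl chain, and the aldolate may equilibrate by retro-aldol cleavage. The fallback moves to a boron-mediated aldol on the O-silylated ketone. From 10, TMSCl and imidazole would give the trimethylsilyl ether (R)-2-chloro-4-[(Z)-oct-2-enyl]-4-(trimethylsilyloxy)cyclopent-2-en-1-one F4. Dicyclohexylboron chloride and Et3N (Et2O, −78 °C) would form the (E)-boron enolate, whose tight chair transition state is reliably anti and which should again react anti to the octenyl chain; addition of 11 would give the aldol (4R,5S)-2-chloro-5-[(1S)-1-hydroxy-2,2-dimethoxyethyl]-4-[(Z)-oct-2-enyl]-4-(trimethylsilyloxy)cyclopent-2-en-1-one F5. PPTS in CH2Cl2 would then close the acetal with loss of the silyl group and return 14.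

Step 13. Hydride may also reduce the C9 ring ketone or the chloro enone if chelation at C5 is incomplete. The fallback replaces the external hydride by an intramolecular one and corrects C5 afterwards. From 20, an Evans–Tishchenko reduction (SmI2 cat., acetaldehyde, THF, −10 °C) transfers hydride from the O7 hemiacetal to the C5 ketone only and would give the 1,3-anti monoacetate, methyl (5S)-5-[(2S,3S,3aS,6aR)-3-acetoxy-5-chloro-6a-[(Z)-oct-2-enyl]-4-oxo-3,3a,4,6a-tetrahydro-2H-cyclopenta[b]furan-2-yl]-5-hydroxypentanoate F6, already carrying the C7 acetate. A Mitsunobu reaction with acetic acid (PPh3, DIAD, toluene, 0 °C) would invert C5 and give 23 directly.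

Further compounds
F1 | step 10 | (3S,3aS,6aR)-5-chloro-3-hydroxy-6a-[(Z)-oct-2-enyl]-2-(phenylselanyl)-2,3,3a,6a-tetrahydro-4H-cyclopenta[b]furan-4-one (C2 epimers) | CCCCC/C=C\C[C@]12C=C(Cl)C(=O)[C@H]1[C@H](O)C([Se]c1ccccc1)O2
F2 | step 10 | methyl 5-[chloro(dimethyl)silyl]pent-4-ynoate | COC(=O)CCC#C[Si](C)(C)Cl
F3 | step 10 | 3-O-[(4-methoxycarbonylbut-1-ynyl)dimethylsilyl] ether of F1 | CCCCC/C=C\C[C@]12C=C(Cl)C(=O)[C@H]1[C@H](O[Si](C)(C)C#CCCC(=O)OC)C([Se]c1ccccc1)O2
F4 | step 7 | (R)-2-chloro-4-[(Z)-oct-2-enyl]-4-(trimethylsilyloxy)cyclopent-2-en-1-one | CCCCC/C=C\C[C@]1(O[Si](C)(C)C)C=C(Cl)C(=O)C1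
F5 | step 7 | (4R,5S)-2-chloro-5-[(1S)-1-hydroxy-2,2-dimethoxyethyl]-4-[(Z)-oct-2-enyl]-4-(trimethylsilyloxy)cyclopent-2-en-1-one | CCCCC/C=C\C[C@]1(O[Si](C)(C)C)C=C(Cl)C(=O)[C@H]1[C@H](O)C(OC)OC
F6 | step 13 | methyl (5S)-5-[(2S,3S,3aS,6aR)-3-acetoxy-5-chloro-6a-[(Z)-oct-2-enyl]-4-oxo-3,3a,4,6a-tetrahydro-2H-cyclopenta[b]furan-2-yl]-5-hydroxypentanoate | CCCCC/C=C\C[C@]12C=C(Cl)C(=O)[C@H]1[C@H](OC(C)=O)[C@H]([C@H](CCCC(=O)OC)O)O2
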